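**Plan**
- Late cuts: the methyl ester/epoxide goes back to a 2-substituted allylic alcohol (Sharpless epoxidation, then oxidation), the C9 ester to its alcohol, and the C9-hydroxy/C1-exomethylene pair to a C1(Me)=C9 alkene through its upper-face epoxide.
- Key cut: the C2–C3 bond of the cyclopentanone together with the C8–O bond. C3 (α to the C4 ketone) sits on ring-fusion carbon C2, which is allylic to C1 and 1,4 to the C8 oxygen across C1–C9; the bicycle is therefore the cis-1,4-carbo-acyloxylation product of a cyclohexa-1,3-diene (C2=C1–C9=C8) carrying a β-keto ester tether on C6.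
- The diene is cut back to (R)-carvone: C6–C5 by Ireland–Claisen rearrangement of a tertiary allylic acetate, C5–C11 by an auxiliary-controlled syn-aldol with acetaldehyde, C4–C3 by malonate acylation.
- Forward: the six-membered ring is that of carvone throughout; the five-membered ring closes in step 16; then the C9 oxygen/exomethylene, the C9 ester and the epoxy ester follow.
- Stereochemistry: C7 from (R)-carvone; C6 by suprafacial [3,3] shift from a hydroxyl-directed epoxide; C5/C11 from the thiazolidinethione auxiliary; C2 and C8 from the tether and anti attack on palladium; C9 from convex-face epoxidation; the epoxide carbon from D-tartrate; the butanoate centre is bought.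

Key step: step 16

Locants used for all intermediates: C1 carries the exocyclic CH2 (a methyl before step 19); C2 and C6 are the ring-fusion carbons; C3–C4(=O)–C5 complete the five-membered ring; C11 is the acetoxy-bearing carbon on C5; C7 carries the three-carbon side chain; C8 the 3-methylpent-2-enoate; C9 the 2-methylbutanoate. "Lower face" is the face of the six-membered ring that carries the C7 side chain.

Assumption: (E)-3-methylpent-2-enoic acid and (R)-2-methylbutanoic acid are purchased as single isomers.

**Step 1**
Reactants: 1 (R)-(−)-carvone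
Product: 2 (5R)-5-(3-hydroxyprop-1-en-2-yl)-2-methylcyclohex-2-en-1-one
Conditions: SeO2 (cat.), t-BuOOH, CH2Cl2, 25 °C
Reagents that add atoms: tert-butyl hydroperoxide, CC(C)(C)OO
Why: Riley oxidation (ene reaction followed by [2,3]-sigmatropic shift) should oxidise the methyl of the isopropenyl group selectively because the ring alkene is an electron-poor enone, and no stereocentre is created.

**Step 2**
Reactants: 2 (5R)-5-(3-hydroxyprop-1-en-2-yl)-2-methylcyclohex-2-en-1-one
Product: 3 (5R)-5-[3-(tert-butyldiphenylsilyloxy)prop-1-en-2-yl]-2-methylcyclohex-2-en-1-one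
Conditions: t-BuPh2SiCl, imidazole, DMF, 25 °C
Reagents that add atoms: tert-butyl(chloro)diphenylsilane, CC(C)(C)[Si](Cl)(c1ccccc1)c1ccccc1
Why: Standard silylation of the primary allylic alcohol, which keeps this alkene out of the hydroxyl-directed epoxidation of step 4 and survives every step up to step 21.

**Step 3**
Reactants: 3 silyl ether of hydroxycarvone
Product: 4 (1R,5R)-5-[3-(tert-butyldiphenylsilyloxy)prop-1-en-2-yl]-2-methylcyclohex-2-en-1-ol (C9 hydroxyl cis to the C7 side chain)
Conditions: NaBH4, CeCl3·7H2O, MeOH, −78 °C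
Reagents that add atoms: none
Why: Luche 1,2-reduction, in which axial hydride delivery to the carvone-type enone should give the pseudo-equatorial C9 alcohol cis to the C7 side chain.

**Step 4**
Reactants: 4 cis-carveol-type allylic alcohol
Product: 5 epoxy alcohol (C1–C2 oxirane oxygen, C9 hydroxyl and C7 side chain all on the lower face)
Conditions: VO(acac)2 (cat.), t-BuOOH, toluene, 0 → 25 °C
Reagents that add atoms: tert-butyl hydroperoxide, CC(C)(C)OO
Why: Hydroxyl-directed epoxidation with VO(acac)2 should deliver oxygen to the ring alkene only and on the face of the C9 hydroxyl, which places the future tertiary C1–O bond on the lower face.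

**Step 5**
Reactants: 5 epoxy alcohol
Product: 7 ene-diol (tertiary C1 hydroxyl and C9 hydroxyl on the lower face; C2=C6 alkene), via hydroxy selenide 6 (not isolated)
Conditions: (PhSe)2, NaBH4, EtOH, 78 °C; then 30% H2O2, THF, 0 → 25 °C
Reagents that add atoms: none
Why: Trans-diaxial SN2 opening of the epoxide by phenylselenolate at the secondary carbon C2 followed by selenoxide syn-elimination, which can only run towards C6 because C1 has no hydrogen, should give the tertiary allylic alcohol with its C1–O configuration unchanged.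

**Step 6**
Reactants: 7 ene-diol
Product: 8 C9 triethylsilyl ether of 7
Conditions: Et3SiCl, imidazole, CH2Cl2, 0 °C
Reagents that add atoms: chlorotriethylsilane, CC[Si](Cl)(CC)CC
Why: Silylation discriminates the secondary C9 hydroxyl from the hindered tertiary one and blocks it during enolate formation in step 8.

**Step 7**
Reactants: 8 C9 silyl ether
Product: 9 tertiary C1 acetate of 8
Conditions: Ac2O, Et3N, DMAP, CH2Cl2, 40 °C
Reagents that add atoms: acetic anhydride, CC(=O)OC(C)=O
Why: DMAP-catalysed acylation of the tertiary allylic alcohol gives the acetate needed for the ester enolate rearrangement, without touching the C1 stereocentre.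

**Step 8**
Reactants: 9 tertiary allylic acetate
Product: 12 C6 acetic acid (CH2CO2H on C6 cis to the C7 side chain and to the C9 silyl ether; C1=C2 alkene), via silyl ketene acetal 10 (not isolated), via trimethylsilyl ester 11 (not isolated)
Conditions: LDA, THF, −78 °C; Me3SiCl, Et3N, −78 → 60 °C; aq. citric acid
Reagents that add atoms: none
Why: Ireland–Claisen rearrangement, a suprafacial [3,3]-sigmatropic shift of the silyl ketene acetal, should form the C6–C5 bond on the face that the C1 oxygen leaves, that is cis to the C7 side chain, while moving the alkene to C1=C2.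

**Step 9**
Reactants: 12 C6 acetic acid; 13 (R)-4-benzyl-1,3-thiazolidine-2-thione
Product: 14 N-acyl thiazolidinethione of 12
Conditions: EDC·HCl, DMAP, CH2Cl2, 0 → 25 °C
Reagents that add atoms: none
Why: Carbodiimide-mediated N-acylation attaches the chiral auxiliary that will control C5 and C11.

**Step 10**
Reactants: 14 N-acyl thiazolidinethione
Product: 15 syn-aldol adduct (C5 R, C11 S; free C11 hydroxyl)
Conditions: TiCl4, i-Pr2NEt, N-methyl-2-pyrrolidinone, CH2Cl2, 0 °C; then MeCHO, −78 → 0 °C
Reagents that add atoms: acetaldehyde, CC=O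
Why: Titanium enolate aldol addition of the N-acyl thiazolidinethione through a chelated Z-enolate and a Zimmerman–Traxler transition state should give the syn adduct whose absolute sense (C5 R, C11 S) is dictated by the (R)-auxiliary and not by the remote C6 centre.

**Step 11**
Reactants: 15 syn-aldol adduct
Product: 16 C11 acetate of 15
Conditions: Ac2O, pyridine, DMAP (cat.), CH2Cl2, 0 °C
Reagents that add atoms: acetic anhydride, CC(=O)OC(C)=O
Why: Acetylation installs the acetate of the target at C11 and prevents lactonisation of this hydroxyl onto the β-keto ester made in step 13.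

**Step 12**
Reactants: 17 Meldrum's acid (2,2-dimethyl-1,3-dioxane-4,6-dione); 18 2,2,2-trichloroethanol
Product: 19 3-oxo-3-(2,2,2-trichloroethoxy)propanoic acid
Conditions: toluene, 110 °C
Reagents that add atoms: none
Why: Alcoholysis of Meldrum's acid with loss of acetone is the standard entry to a malonic half ester, here one whose ester can later be removed reductively.

**Step 13**
Reactants: 16 acetylated aldol adduct; 19 3-oxo-3-(2,2,2-trichloroethoxy)propanoic acid
Product: 20 2,2,2-trichloroethyl β-keto ester (C3 methylene between the C4 ketone and the ester; C5 R, C11 S; C9 silyl ether retained)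
Conditions: MgCl2, imidazole, THF, 25 → 40 °C
Reagents that add atoms: none
Why: Decarboxylative Claisen-type acylation of the magnesium enolate of the malonic half ester by the activated N-acyl thiazolidinethione should give the β-keto ester under conditions too weakly basic to enolise C5, so that C5 and C11 are retained.

**Step 14**
Reactants: 20 β-keto ester with C9 silyl ether
Product: 21 C9 allylic alcohol
Conditions: HF·pyridine, pyridine, THF, 0 °C
Reagents that add atoms: none
Why: The secondary triethylsilyl ether is cleaved far faster by buffered HF than the tert-butyldiphenylsilyl ether, which frees the C9 hydroxyl alone.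

**Step 15**
Reactants: 21 C9 allylic alcohol
Product: 22 cyclohexa-1,3-diene β-keto ester (C2=C1(Me)–C9=C8; C6 and C7 substituents cis)
Conditions: Burgess reagent (MeO2CN–SO2NEt3), benzene, 50 °C
Reagents that add atoms: none
Why: Burgess dehydration, a syn-elimination of the C9 sulfamate that can only take a hydrogen from C8 because C1 carries none, should give the C2=C1–C9=C8 diene without disturbing C6 or C7.

**Step 16**
Reactants: 22 cyclohexa-1,3-diene β-keto ester; 23 (E)-3-methylpent-2-enoic acid
Product: 24 cis-fused bicyclic β-keto ester (new C2–C3 bond and C8 3-methylpent-2-enoate both on the lower face; C1(Me)=C9 alkene; C3 epimers)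
Conditions: Pd(OAc)2 (5 mol%), p-benzoquinone (1.5 equiv), LiCl (0.2 equiv), LiOH·H2O (2 equiv), 23 (8 equiv), acetone, 25 °C
Reagents that add atoms: none
Why: Proposed new method: Pd(OAc)2 should bind the cyclohexa-1,3-diene on the upper face, opposite the C6 and C7 substituents, the enol carbon C3 of the β-keto ester then attacks the diene terminus C2 from the lower face in an outer-sphere trans-carbopalladation (5-exo-trig closure of the cyclopentanone), and the resulting η3-allyl palladium unit over C1–C9–C8, activated by coordinated benzoquinone and kept free of inner-sphere carboxylate by chloride, is opened at C8 by external 3-methylpent-2-enoate anti to the metal before benzoquinone reoxidises zerovalent palladium to divalent palladium. The closest known reaction types are the chloride-mediated cis-1,4-diacyloxylation of cyclohexa-1,3-dienes with Pd(OAc)2 and benzoquinone, its intramolecular variants with tethered oxygen, nitrogen and allylsilane nucleophiles, and the outer-sphere addition of enolic β-dicarbonyl compounds to alkenes activated by divalent palladium. C2 is set by the three-atom tether anchored at C6, which permits only the cis ring fusion, and C8 is set by the anti attack of the carboxylate, which places the ester cis to the new C2–C3 bond on the hindered lower face that direct oxygenation could not reach. C3 becomes a stereocentre of no consequence because its ester is removed in step 17. The step needs carbon and not oxygen attack of the enol, which the 5-exo geometry of the carbon attack should favour, and carboxylate attack at C8 and not at C1, which the methyl group secures by making C1 a tertiary terminus.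

**Step 17**
Reactants: 24 bicyclic β-keto ester
Product: 26 cis-hydrindenone (C3 methylene; C8 ester; C1(Me)=C9 alkene), via β-keto acid 25 (not isolated)
Conditions: Zn, AcOH–THF, 25 → 40 °C
Reagents that add atoms: none
Why: Zinc reduces the trichloroethyl ester to the β-keto acid, which loses CO2 through an enol directed towards C3, so C5 is not epimerised and the allylic C8 ester and the β-acetoxy ketone are left alone.

**Step 18**
Reactants: 26 cis-hydrindenone
Product: 27 C1–C9 epoxide (oxirane oxygen on the upper face)
Conditions: dimethyldioxirane, acetone, −20 °C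
Reagents that add atoms: dimethyldioxirane, CC1(C)OO1
Why: Electrophilic epoxidation by dimethyldioxirane should select the trisubstituted C1=C9 alkene over the 1,1-disubstituted and the conjugated ones and approach from the convex upper face, anti to the C8 ester and the C2–C3 bond, which sets the C9–O configuration.

**Step 19**
Reactants: 27 C1–C9 epoxide
Product: 28 C9 allylic alcohol with C1 exocyclic methylene (hydroxyl on the upper face, trans to the C8 ester)
Conditions: Cp2TiCl2, Zn, THF, 25 °C; then 0.5 M HCl, 0 °C
Reagents that add atoms: none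
Why: Homolytic epoxide opening by trivalent titanium (Cp2TiCl) gives the tertiary C1 radical, whose capture by a second Cp2TiCl and β-hydride elimination towards the unhindered methyl group should give the exocyclic methylene and the C9 alcohol with retention at C9.

**Step 20**
Reactants: 28 C9 allylic alcohol; 29 (R)-2-methylbutanoic acid
Product: 30 C9 (R)-2-methylbutanoate
Conditions: EDC·HCl, DMAP, CH2Cl2, 0 → 25 °C
Reagents that add atoms: none
Why: Steglich esterification acylates the allylic C9 alcohol with retention and without exposing the α-stereocentre of the acid to a ketene pathway.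

**Step 21**
Reactants: 30 C9 ester with silyl-protected side chain
Product: 31 primary allylic alcohol (C7 side chain C(=CH2)CH2OH)
Conditions: HF·pyridine, pyridine, THF, 25 °C
Reagents that add atoms: none
Why: Buffered HF cleaves the remaining silyl ether under conditions that leave the three esters and the β-acetoxy ketone untouched.

**Step 22**
Reactants: 31 primary allylic alcohol
Product: 32 2,3-epoxy alcohol (quaternary epoxide carbon as in the target)
Conditions: Ti(OiPr)4, D-(−)-diethyl tartrate, t-BuOOH, 4 Å molecular sieves, CH2Cl2, −20 °C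
Reagents that add atoms: tert-butyl hydroperoxide, CC(C)(C)OO
Why: Sharpless asymmetric epoxidation acts only on the free allylic alcohol, and the D-(−)-tartrate ligand should set the quaternary epoxide carbon by reagent control.

**Step 23**
Reactants: 32 2,3-epoxy alcohol
Product: 34 epoxy acid, via epoxy aldehyde 33 (not isolated)
Conditions: TEMPO (cat.), PhI(OAc)2, MeCN–H2O, 25 °C
Reagents that add atoms: water, O
Why: Oxoammonium (TEMPO) oxidation takes the primary alcohol through the aldehyde hydrate to the acid and does not react with the exocyclic alkene or the epoxide.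

**Step 24**
Reactants: 34 epoxy acid
Product: 35 target compound
Conditions: Me3SiCHN2, MeOH–toluene, 0 °C
Reagents that add atoms: trimethylsilyldiazomethane, C[Si](C)(C)C=[N+]=[N-]
Why: Methylation of the acid with the diazoalkane is neutral and leaves the epoxide, the esters and the C5 centre intact.

**Compound list**
1 | (R)-(−)-carvone | CC1=CC[C@@H](C(C)=C)CC1=O | starting material
2 | (5R)-5-(3-hydroxyprop-1-en-2-yl)-2-methylcyclohex-2-en-1-one | CC1=CC[C@@H](C(=C)CO)CC1=O | intermediate
3 | (5R)-5-[3-(tert-butyldiphenylsilyloxy)prop-1-en-2-yl]-2-methylcyclohex-2-en-1-one | CC1=CC[C@@H](C(=C)CO[Si](c2ccccc2)(c2ccccc2)C(C)(C)C)CC1=O | intermediate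
4 | (1R,5R)-5-[3-(tert-butyldiphenylsilyloxy)prop-1-en-2-yl]-2-methylcyclohex-2-en-1-ol | CC1=CC[C@@H](C(=C)CO[Si](c2ccccc2)(c2ccccc2)C(C)(C)C)C[C@H]1O | intermediate
5 | epoxy alcohol, oxirane oxygen cis to the hydroxyl and to the side chain | C[C@@]12[C@@H](O1)C[C@@H](C(=C)CO[Si](c3ccccc3)(c3ccccc3)C(C)(C)C)C[C@H]2O | intermediate
6 | hydroxy selenide, phenylselanyl on C2 trans to the tertiary hydroxyl | C[C@]1(O)[C@H]([Se]c2ccccc2)C[C@@H](C(=C)CO[Si](c2ccccc2)(c2ccccc2)C(C)(C)C)C[C@H]1O | intermediate
7 | ene-diol, tertiary C1 and secondary C9 hydroxyls cis to the C7 side chain, C2=C6 alkene | C[C@]1(O)C=C[C@@H](C(=C)CO[Si](c2ccccc2)(c2ccccc2)C(C)(C)C)C[C@H]1O | intermediate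
8 | C9 triethylsilyl ether of 7 | C[C@]1(O)C=C[C@@H](C(=C)CO[Si](c2ccccc2)(c2ccccc2)C(C)(C)C)C[C@H]1O[Si](CC)(CC)CC | intermediate
9 | tertiary C1 acetate of 8 | C[C@]1(OC(C)=O)C=C[C@@H](C(=C)CO[Si](c2ccccc2)(c2ccccc2)C(C)(C)C)C[C@H]1O[Si](CC)(CC)CC | intermediate
10 | trimethylsilyl ketene acetal of 9 | C[C@]1(OC(=C)O[Si](C)(C)C)C=C[C@@H](C(=C)CO[Si](c2ccccc2)(c2ccccc2)C(C)(C)C)C[C@H]1O[Si](CC)(CC)CC | intermediate
11 | trimethylsilyl ester of 12 | CC1=C[C@@H](CC(=O)O[Si](C)(C)C)[C@@H](C(=C)CO[Si](c2ccccc2)(c2ccccc2)C(C)(C)C)C[C@H]1O[Si](CC)(CC)CC | intermediate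
12 | C6 acetic acid, substituents on C6, C7 and C9 all cis, C1=C2 alkene | CC1=C[C@@H](CC(=O)O)[C@@H](C(=C)CO[Si](c2ccccc2)(c2ccccc2)C(C)(C)C)C[C@H]1O[Si](CC)(CC)CC | intermediate
13 | (R)-4-benzyl-1,3-thiazolidine-2-thione | S=C1N[C@H](Cc2ccccc2)CS1 | starting material
14 | N-acyl thiazolidinethione of 12 | CC1=C[C@@H](CC(=O)N2[C@H](Cc3ccccc3)CSC2=S)[C@@H](C(=C)CO[Si](c2ccccc2)(c2ccccc2)C(C)(C)C)C[C@H]1O[Si](CC)(CC)CC | intermediate
15 | syn-aldol adduct (C5 R, C11 S) | CC1=C[C@@H]([C@@H](C(=O)N2[C@H](Cc3ccccc3)CSC2=S)[C@H](C)O)[C@@H](C(=C)CO[Si](c2ccccc2)(c2ccccc2)C(C)(C)C)C[C@H]1O[Si](CC)(CC)CC | intermediate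
16 | C11 acetate of 15 | CC1=C[C@@H]([C@@H](C(=O)N2[C@H](Cc3ccccc3)CSC2=S)[C@H](C)OC(C)=O)[C@@H](C(=C)CO[Si](c2ccccc2)(c2ccccc2)C(C)(C)C)C[C@H]1O[Si](CC)(CC)CC | intermediate
17 | Meldrum's acid | CC1(C)OC(=O)CC(=O)O1 | starting material
18 | 2,2,2-trichloroethanol | OCC(Cl)(Cl)Cl | starting material
19 | 3-oxo-3-(2,2,2-trichloroethoxy)propanoic acid | OC(=O)CC(=O)OCC(Cl)(Cl)Cl | intermediate
20 | 2,2,2-trichloroethyl (4R,5S)-5-acetoxy-3-oxo-4-(cyclohexenyl)hexanoate, C9 silyl ether | CC1=C[C@@H]([C@@H](C(=O)CC(=O)OCC(Cl)(Cl)Cl)[C@H](C)OC(C)=O)[C@@H](C(=C)CO[Si](c2ccccc2)(c2ccccc2)C(C)(C)C)C[C@H]1O[Si](CC)(CC)CC | intermediate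
21 | C9 allylic alcohol from 20 | CC1=C[C@@H]([C@@H](C(=O)CC(=O)OCC(Cl)(Cl)Cl)[C@H](C)OC(C)=O)[C@@H](C(=C)CO[Si](c2ccccc2)(c2ccccc2)C(C)(C)C)C[C@H]1O | intermediate
22 | cyclohexa-1,3-diene β-keto ester, C6 and C7 substituents cis | CC1=C[C@@H]([C@@H](C(=O)CC(=O)OCC(Cl)(Cl)Cl)[C@H](C)OC(C)=O)[C@@H](C(=C)CO[Si](c2ccccc2)(c2ccccc2)C(C)(C)C)C=C1 | intermediate
23 | (E)-3-methylpent-2-enoic acid | OC(=O)/C=C(\C)CC | starting material
24 | cis-fused bicyclic β-keto ester, C8 ester cis to the C2–C3 bond, C1(Me)=C9 alkene, C3 epimers | CC=1[C@H]2C(C(=O)OCC(Cl)(Cl)Cl)C(=O)[C@@H]([C@H](C)OC(C)=O)[C@H]2[C@@H](C(=C)CO[Si](c3ccccc3)(c3ccccc3)C(C)(C)C)[C@@H](OC(=O)/C=C(\C)CC)C=1 | intermediate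
25 | β-keto acid from 24 | CC=1[C@H]2C(C(=O)O)C(=O)[C@@H]([C@H](C)OC(C)=O)[C@H]2[C@@H](C(=C)CO[Si](c3ccccc3)(c3ccccc3)C(C)(C)C)[C@@H](OC(=O)/C=C(\C)CC)C=1 | intermediate
26 | cis-hydrindenone with C8 ester and C1(Me)=C9 alkene | CC=1[C@H]2CC(=O)[C@@H]([C@H](C)OC(C)=O)[C@H]2[C@@H](C(=C)CO[Si](c3ccccc3)(c3ccccc3)C(C)(C)C)[C@@H](OC(=O)/C=C(\C)CC)C=1 | intermediate
27 | C1–C9 epoxide, oxygen on the upper face | C[C@@]12[C@H]3CC(=O)[C@@H]([C@H](C)OC(C)=O)[C@H]3[C@@H](C(=C)CO[Si](c4ccccc4)(c4ccccc4)C(C)(C)C)[C@@H](OC(=O)/C=C(\C)CC)[C@@H]1O2 | intermediate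
28 | C9 allylic alcohol with C1 exocyclic methylene, hydroxyl trans to the C8 ester | C=C1[C@H]2CC(=O)[C@@H]([C@H](C)OC(C)=O)[C@H]2[C@@H](C(=C)CO[Si](c3ccccc3)(c3ccccc3)C(C)(C)C)[C@@H](OC(=O)/C=C(\C)CC)[C@@H]1O | intermediate
29 | (R)-2-methylbutanoic acid | OC(=O)[C@H](C)CC | starting material
30 | C9 (R)-2-methylbutanoate, side chain still silylated | C=C1[C@H]2CC(=O)[C@@H]([C@H](C)OC(C)=O)[C@H]2[C@@H](C(=C)CO[Si](c3ccccc3)(c3ccccc3)C(C)(C)C)[C@@H](OC(=O)/C=C(\C)CC)[C@@H]1OC(=O)[C@H](C)CC | intermediate
31 | primary allylic alcohol | C=C1[C@H]2CC(=O)[C@@H]([C@H](C)OC(C)=O)[C@H]2[C@@H](C(=C)CO)[C@@H](OC(=O)/C=C(\C)CC)[C@@H]1OC(=O)[C@H](C)CC | intermediate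
32 | 2,3-epoxy alcohol | C=C1[C@H]2CC(=O)[C@@H]([C@H](C)OC(C)=O)[C@H]2[C@@H]([C@@]3(CO)CO3)[C@@H](OC(=O)/C=C(\C)CC)[C@@H]1OC(=O)[C@H](C)CC | intermediate
33 | epoxy aldehyde | C=C1[C@H]2CC(=O)[C@@H]([C@H](C)OC(C)=O)[C@H]2[C@@H]([C@@]3(C=O)CO3)[C@@H](OC(=O)/C=C(\C)CC)[C@@H]1OC(=O)[C@H](C)CC | intermediate
34 | epoxy acid | C=C1[C@H]2CC(=O)[C@@H]([C@H](C)OC(C)=O)[C@H]2[C@@H]([C@@]3(C(=O)O)CO3)[C@@H](OC(=O)/C=C(\C)CC)[C@@H]1OC(=O)[C@H](C)CC | intermediate
35 | target compound | C=C1[C@H]2CC(=O)[C@@H]([C@H](C)OC(C)=O)[C@H]2[C@@H]([C@@]2(C(=O)OC)CO2)[C@@H](OC(=O)/C=C(\C)CC)[C@@H]1OC(=O)[C@H](C)CC | target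

**Step count and risks**
Total: 24 steps. Longest linear sequence: 23 steps (steps 1–11 and 13–24 from (R)-carvone).

Steps most likely to fail:

Step 16 (proposed new method). The tethered enol carbon may fail to engage the palladium–diene complex, so that carboxylate adds at both diene termini, or the enol may attack through oxygen. The fallback separates the two events with known chemistry and sets out from 22. The standard chloride-mediated cis-1,4-diacyloxylation (Pd(OAc)2, p-benzoquinone, LiCl, lithium salt of 23 in 23/acetone) should give the cis-1,4-bis(3-methylpent-2-enoate) F1, both esters on the lower face. F1 is then closed by a Tsuji–Trost allylic alkylation with zerovalent palladium (Pd(PPh3)4, N,O-bis(trimethylsilyl)acetamide, KOAc, THF, 50 °C). Ionisation of the C2 ester anti to the metal and anti attack of the β-keto ester enolate give net retention at C2; only the five-membered closure is geometrically possible and the C8 ester stays. This returns to the route at 24.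

Step 19. Hydrogen may be lost from C2 instead of from the methyl group, or the C8 acyl group may migrate to the titanium-bound C9 oxygen. The fallback sets out from 27 and replaces the radical opening by an ionic one. Lewis-acid-catalysed opening with benzeneselenol (PhSeH, BF3·OEt2 cat., CH2Cl2, −78 °C) at the tertiary carbon C1 with inversion should give the hydroxy selenide F2, selenium on the lower face. Oxidation (H2O2, pyridine, 0 °C) then triggers selenoxide syn-elimination. The C2 hydrogen is on the upper face and elimination towards the carbinol carbon is disfavoured, so only the methyl hydrogens are available. This returns to the route at 28.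

Step 15. The Burgess reagent may be consumed by the enol of the β-keto ester, or the allylic sulfamate may ionise before it eliminates. The fallback sets out from 16 and changes the order of events so that the dehydration is done before the β-keto ester exists. Cleavage of the triethylsilyl ether (HF·pyridine) gives the hydroxy thioimide F3, Burgess dehydration gives the diene thioimide F4, and acyl transfer to 19 (MgCl2, imidazole, THF) then returns to the route at 22.

**Further compounds**
F1 | step 16 | cis-1,4-bis[(E)-3-methylpent-2-enoate] of the cyclohexene, esters at C2 and C8 on the lower face, β-keto ester tether intact | CC=1[C@@H](OC(=O)/C=C(\C)CC)[C@@H]([C@@H](C(=O)CC(=O)OCC(Cl)(Cl)Cl)[C@H](C)OC(C)=O)[C@@H](C(=C)CO[Si](c2ccccc2)(c2ccccc2)C(C)(C)C)[C@@H](OC(=O)/C=C(\C)CC)C=1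
F2 | step 19 | hydroxy selenide, phenylselanyl on C1 (lower face), hydroxyl on C9 (upper face) | C[C@]1([Se]c4ccccc4)[C@H]2CC(=O)[C@@H]([C@H](C)OC(C)=O)[C@H]2[C@@H](C(=C)CO[Si](c3ccccc3)(c3ccccc3)C(C)(C)C)[C@@H](OC(=O)/C=C(\C)CC)[C@@H]1O
F3 | step 15 | hydroxy thioimide (16 without the triethylsilyl group) | CC1=C[C@@H]([C@@H](C(=O)N2[C@H](Cc3ccccc3)CSC2=S)[C@H](C)OC(C)=O)[C@@H](C(=C)CO[Si](c2ccccc2)(c2ccccc2)C(C)(C)C)C[C@H]1O
F4 | step 15 | diene thioimide | CC1=C[C@@H]([C@@H](C(=O)N2[C@H](Cc3ccccc3)CSC2=S)[C@H](C)OC(C)=O)[C@@H](C(=C)CO[Si](c2ccccc2)(c2ccccc2)C(C)(C)C)C=C1
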